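**Retrosynthetic overview**
1. C2–phenyl bond: the target comes from the 6-terpenyl-5-hydroxy-7-methoxychromone and phenylboronic acid; a catalyst-controlled 1,4-addition sets C2.
2. Rings A and C are made in one flask. The chromone comes from a 3-terpenyl-4-methoxy-2-pyrone that carries a 4-(dimethylamino)-2-oxobut-3-enyl chain at C6, by lactone opening, Claisen closure of ring A, then chromone closure of ring C.
3. The C4–C4a bond comes from lateral acylation of the pyrone 6-methyl group with 3-ethoxyacryloyl chloride, after O-methylation.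
4. The terpene–C6 bond is made before ring A exists, from triacetic acid lactone and (R)-α-phellandrene. The pyrone has only one nucleophilic carbon, and the new stereocentre is set trans to the purchased one.
5. Ring order: the cyclohexene and phenyl rings are purchased. The pyrone ring is sacrificed, ring A forms first and ring C second in the same operation.

Assumption: (R)-(−)-α-phellandrene of high enantiomeric purity is used (the crystalline first product is recrystallised to upgrade it), and the rhodium catalyst follows the usual facial model of (S)-biaryl bisphosphines; the antipodal ligand is equally available.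

**Step 1**
Reactants: 1 4-hydroxy-6-methyl-2H-pyran-2-one (triacetic acid lactone); 2 (R)-(−)-α-phellandrene
Product: 4 4-hydroxy-6-methyl-3-[(1R,6R)-3-methyl-6-(propan-2-yl)cyclohex-2-en-1-yl]-2H-pyran-2-one, via menthenyl allyl cation 3 (not isolated)
Conditions: TsOH·H2O (10 mol %), MeNO2–CH2Cl2 1:1, 0 → 23 °C, 2 (1.2 equiv) added over 1 h; recrystallise
Reagents that add atoms: none
Why: Acid-catalysed hydroalkylation of a 1,3-diene (Friedel–Crafts-type allylation of a vinylogous acid, the reaction type used to join phenols and α-phellandrene): protonation at the diene terminus next to the CH2 group gives allyl cation 3 without touching the isopropyl-bearing stereocentre, C3 is the only carbon nucleophile of 1 so no pyrone regioisomers arise, and attack at the secondary allyl terminus anti to the isopropyl group sets the new stereocentre trans, (1R,6R).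

**Step 2**
Reactants: 4 4-hydroxy-6-methyl-3-[(1R,6R)-3-methyl-6-(propan-2-yl)cyclohex-2-en-1-yl]-2H-pyran-2-one
Product: 5 4-methoxy-6-methyl-3-[(1R,6R)-3-methyl-6-(propan-2-yl)cyclohex-2-en-1-yl]-2H-pyran-2-one
Conditions: Me2SO4 (1.2 equiv), K2CO3 (1.5 equiv), acetone, 56 °C
Reagents that add atoms: dimethyl sulfate, COS(=O)(=O)OC
Why: Williamson-type O-methylation of the acidic vinylogous carboxylic OH, which under K2CO3/Me2SO4 gives the 4-methoxy-2-pyrone series; this oxygen becomes the 7-methoxy group and no stereocentre is affected.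

**Step 3**
Reactants: 5 4-methoxy-6-methyl-3-[(1R,6R)-3-methyl-6-(propan-2-yl)cyclohex-2-en-1-yl]-2H-pyran-2-one; 6 (2E)-3-ethoxyprop-2-enoyl chloride
Product: 9 6-[(3E)-4-(dimethylamino)-2-oxobut-3-en-1-yl]-4-methoxy-3-[(1R,6R)-3-methyl-6-(propan-2-yl)cyclohex-2-en-1-yl]-2H-pyran-2-one, via lithiated pyrone 7 (not isolated), via ethoxyenone 8 (not isolated)
Conditions: 5 (2.0 equiv), LiN(iPr)2 (2.0 equiv), THF, −78 °C; 6 (1.0 equiv), −78 → −30 °C; AcOH (1.1 equiv), then Me2NH (2 M in THF, 3 equiv), 0 → 23 °C; surplus 5 recovered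
Reagents that add atoms: dimethylamine, CNC
Why: Vinylogous (lateral) deprotonation of the 6-methyl group, clean here because C3 is blocked, then Claisen-type C-acylation by the non-enolisable acid chloride (a second equivalent of 7 takes up the acidic proton of the product) and addition–elimination of Me2NH on the β-ethoxyenone give a base-stable vinylogous amide that cannot act as a Michael acceptor in the next step; no stereocentre is formed.

**Step 4**
Reactants: 9 6-[(3E)-4-(dimethylamino)-2-oxobut-3-en-1-yl]-4-methoxy-3-[(1R,6R)-3-methyl-6-(propan-2-yl)cyclohex-2-en-1-yl]-2H-pyran-2-one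
Product: 12 5-hydroxy-7-methoxy-6-[(1R,6R)-3-methyl-6-(propan-2-yl)cyclohex-2-en-1-yl]-4H-chromen-4-one, via ring-opened diketo ester 10 (not isolated), via aryl enaminone 11 (not isolated)
Conditions: KOMe (3 equiv), MeOH, 0 → 65 °C, 6 h; then 2 M HCl to pH 1, 23 °C, 1 h
Reagents that add atoms: none
Why: Proposed new method: methoxide opens the enol lactone to ester 10, which keeps the ester cis to the CH2 group, the methylene between the two carbonyls attacks that ester in a biomimetic Claisen (Dieckmann-type) cyclisation that aromatises to ring A (11), and on acidification the unhindered phenol para to the terpene adds to the protonated enaminone and expels Me2NH to close ring C while the other phenol stays locked in its terpene-buttressed hydrogen bond to the ketone; the closest known reaction types are the base-induced conversion of 6-(2-oxoalkyl)-4-methoxy-2-pyrones into 2,6-dihydroxy-4-methoxyaryl ketones and the acid cyclisation of 2-hydroxyaryl enaminones to chromones, and no stereocentre is formed or touched.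

**Step 5**
Reactants: 12 5-hydroxy-7-methoxy-6-[(1R,6R)-3-methyl-6-(propan-2-yl)cyclohex-2-en-1-yl]-4H-chromen-4-one; 13 phenylboronic acid
Product: 14 (2S)-5-hydroxy-7-methoxy-6-[(1R,6R)-3-methyl-6-(propan-2-yl)cyclohex-2-en-1-yl]-2-phenyl-2,3-dihydro-4H-chromen-4-one
Conditions: [Rh(OH)(cod)]2 (1.5 mol %), (S)-MeO-F12-BIPHEP [(S)-2,2'-bis[bis(3,4,5-trifluorophenyl)phosphino]-6,6'-dimethoxy-1,1'-biphenyl] (3.3 mol %), 13 (3 equiv), toluene–H2O 10:1, 40 °C
Reagents that add atoms: none
Why: Hayashi–Miyaura asymmetric 1,4-addition of an arylboronic acid to a chromone: phenylrhodium bound to the electron-poor (S)-biaryl bisphosphine inserts the C2=C3 bond on one face only, so C2 is set (S) by the catalyst independently of the remote terpene centres, the near-neutral medium avoids retro-oxa-Michael epimerisation, and the isolated trisubstituted alkene is inert.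

**Compound list**
1 | 4-hydroxy-6-methyl-2H-pyran-2-one (triacetic acid lactone) | CC1=CC(O)=CC(=O)O1 | starting material
2 | (R)-(−)-α-phellandrene, (5R)-2-methyl-5-(propan-2-yl)cyclohexa-1,3-diene | CC1=CC[C@@H](C=C1)C(C)C | starting material
3 | (4R)-1-methyl-4-(propan-2-yl)cyclohex-2-en-1-ylium (menthenyl allyl cation) | C1=C[C+](C)CC[C@@H]1C(C)C | intermediate
4 | 4-hydroxy-6-methyl-3-[(1R,6R)-3-methyl-6-(propan-2-yl)cyclohex-2-en-1-yl]-2H-pyran-2-one | CC1=CC(O)=C([C@H]2C=C(C)CC[C@@H]2C(C)C)C(=O)O1 | intermediate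
5 | 4-methoxy-6-methyl-3-[(1R,6R)-3-methyl-6-(propan-2-yl)cyclohex-2-en-1-yl]-2H-pyran-2-one | CC1=CC(OC)=C([C@H]2C=C(C)CC[C@@H]2C(C)C)C(=O)O1 | intermediate
6 | (2E)-3-ethoxyprop-2-enoyl chloride | CCO/C=C/C(Cl)=O | starting material
7 | lithium salt of 5 deprotonated at the 6-methyl group | [Li+].[CH2-]C1=CC(OC)=C([C@H]2C=C(C)CC[C@@H]2C(C)C)C(=O)O1 | intermediate
8 | 6-[(3E)-4-ethoxy-2-oxobut-3-en-1-yl]-4-methoxy-3-[(1R,6R)-3-methyl-6-(propan-2-yl)cyclohex-2-en-1-yl]-2H-pyran-2-one | CCO/C=C/C(=O)CC1=CC(OC)=C([C@H]2C=C(C)CC[C@@H]2C(C)C)C(=O)O1 | intermediate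
9 | 6-[(3E)-4-(dimethylamino)-2-oxobut-3-en-1-yl]-4-methoxy-3-[(1R,6R)-3-methyl-6-(propan-2-yl)cyclohex-2-en-1-yl]-2H-pyran-2-one | CN(C)/C=C/C(=O)CC1=CC(OC)=C([C@H]2C=C(C)CC[C@@H]2C(C)C)C(=O)O1 | intermediate
10 | methyl (2E,8E)-9-(dimethylamino)-3-methoxy-2-[(1R,6R)-3-methyl-6-(propan-2-yl)cyclohex-2-en-1-yl]-5,7-dioxonona-2,8-dienoate | CN(C)/C=C/C(=O)CC(=O)C/C(OC)=C(\C(=O)OC)[C@H]1C=C(C)CC[C@@H]1C(C)C | intermediate
11 | (2E)-1-{2,6-dihydroxy-4-methoxy-3-[(1R,6R)-3-methyl-6-(propan-2-yl)cyclohex-2-en-1-yl]phenyl}-3-(dimethylamino)prop-2-en-1-one | CN(C)/C=C/C(=O)c1c(O)cc(OC)c([C@H]2C=C(C)CC[C@@H]2C(C)C)c1O | intermediate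
12 | 5-hydroxy-7-methoxy-6-[(1R,6R)-3-methyl-6-(propan-2-yl)cyclohex-2-en-1-yl]-4H-chromen-4-one | COc1cc2OC=CC(=O)c2c(O)c1[C@H]1C=C(C)CC[C@@H]1C(C)C | intermediate
13 | phenylboronic acid | OB(O)c1ccccc1 | starting material
14 | (2S)-5-hydroxy-7-methoxy-6-[(1R,6R)-3-methyl-6-(propan-2-yl)cyclohex-2-en-1-yl]-2-phenyl-2,3-dihydro-4H-chromen-4-one | COc1cc2c(c(O)c1[C@H]1C=C(C)CC[C@@H]1C(C)C)C(=O)C[C@@H](c1ccccc1)O2 | target

Total step count: 5. Longest linear sequence: 5 (1 → 4 → 5 → 9 → 12 → 14).

**Steps most likely to fail**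

Step 4 is the most exposed. The ester that must be attacked is hindered by the terpene and deactivated by the β-methoxy group. The final closure could also use the phenol next to the terpene and give the 8-substituted chromone. If either problem dominates, the two rings are closed separately and in the reverse order, setting out from 9. Heating 9 in methanolic HCl methanolyses the lactone, and the freed enol oxygen then displaces Me2NH from the activated enaminone. This gives methyl (2E)-3-methoxy-2-[(1R,6R)-3-methyl-6-(propan-2-yl)cyclohex-2-en-1-yl]-4-(4-oxo-4H-pyran-2-yl)but-2-enoate F1, in which the ring oxygen is already fixed para to the terpene. KOtBu (1.1 equiv) in THF at 0 °C then closes ring A by attack of the pyranone dienolate on the ester, and the route is rejoined at 12.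

Step 1 is second. Reversible proton transfer can shuttle 2 through achiral α-terpinene and erode the enantiomeric purity. The free 4-OH of 4 can also add to the new ring alkene. The fallback sets out from 1 and generates the cation by ionisation instead of protonation. Purchased (R)-(−)-piperitone is reduced with LiAlH4 to (6R)-3-methyl-6-(propan-2-yl)cyclohex-2-en-1-ol F2 (piperitol, cis/trans mixture; both isomers ionise to the same cation 3). F2 is coupled with 1 by a Lewis-acid dehydrative SN1 allylation (BF3·OEt2, 20 mol %, CH2Cl2–MeNO2, −30 °C), which returns to the route at 4.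

Step 5 is third. Chromones are sluggish acceptors, the chelated phenol can protonate the arylrhodium species, and the site is crowded. The fallback sets the C2 stereocentre by hydride delivery instead of aryl delivery and sets out from 5.
- Anion 7 is acylated with phenylpropioloyl chloride to give 4-methoxy-3-[(1R,6R)-3-methyl-6-(propan-2-yl)cyclohex-2-en-1-yl]-6-(2-oxo-4-phenylbut-3-yn-1-yl)-2H-pyran-2-one F3.
- KOMe in MeOH converts F3 in one flask into 5-hydroxy-7-methoxy-6-[(1R,6R)-3-methyl-6-(propan-2-yl)cyclohex-2-en-1-yl]-2-phenyl-4H-chromen-4-one F4. The sequence is lactone opening, irreversible oxa-addition to the ynone and ring A closure.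
- Asymmetric conjugate reduction with copper hydride follows, using Cu(OAc)2 (5 mol %), the DTBM-SEGPHOS antipode that gives (2S), (EtO)2MeSiH and t-BuOH in toluene at 0 °C, with NH4F work-up. This returns to the route at 14.

**Further compounds**
F1 | step 4 | methyl (2E)-3-methoxy-2-[(1R,6R)-3-methyl-6-(propan-2-yl)cyclohex-2-en-1-yl]-4-(4-oxo-4H-pyran-2-yl)but-2-enoate | COC(=O)/C([C@H]1C=C(C)CC[C@@H]1C(C)C)=C(\CC1=CC(=O)C=CO1)OC
F2 | step 1 | (6R)-3-methyl-6-(propan-2-yl)cyclohex-2-en-1-ol (piperitol, cis/trans mixture) | OC1C=C(C)CC[C@@H]1C(C)C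
F3 | step 5 | 4-methoxy-3-[(1R,6R)-3-methyl-6-(propan-2-yl)cyclohex-2-en-1-yl]-6-(2-oxo-4-phenylbut-3-yn-1-yl)-2H-pyran-2-one | COC1=C([C@H]2C=C(C)CC[C@@H]2C(C)C)C(=O)OC(CC(=O)C#Cc2ccccc2)=C1
F4 | step 5 | 5-hydroxy-7-methoxy-6-[(1R,6R)-3-methyl-6-(propan-2-yl)cyclohex-2-en-1-yl]-2-phenyl-4H-chromen-4-one | COc1cc2OC(c3ccccc3)=CC(=O)c2c(O)c1[C@H]1C=C(C)CC[C@@H]1C(C)C
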